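Count L, E and Z as fractions of the Z charged: in a run they then add up to about one, and the bound part, L plus E, is one minus the free Z.

| flask | Z | Q | remark | time |
|---|---|---|---|---|
| north-east | 10 mM | 6 mM (in portions, 3) | run made earlier; portions every 1.0 min |  |
| south-west | 10 mM | 9 mM (in portions, 3) | run made earlier; portions every 1.0 min |  |
| south | 15 mM | 12 mM (in portions, 3) | run made earlier; portions every 1.0 min |  |
| flask | 10 mM | 12.0 mM (in portions, 3) | the portions of Q follow each other after 1.0 min, the first at the start | 3.0 min |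

| run | time / min | L / % | E / % | Z / % |
|---|---|---|---|---|
| north-east | 0.250 | 3.0 | 8.4 | 88.3 |
| north-east | 0.667 | 1.7 | 8.6 | 89.1 |
| north-east | 1.50 | 4.5 | 13.7 | 83.2 |
| north-east | 4.00 | 1.8 | 8.3 | 89.5 |
| south-west | 0.833 | 2.2 | 10.1 | 86.4 |
| south-west | 2.00 | 4.2 | 15.0 | 80.6 |
| south-west | 2.50 | 6.9 | 22.8 | 70.5 |
| south-west | 4.00 | 3.9 | 11.2 | 84.5 |
| south | 0.250 | 4.4 | 12.8 | 81.7 |
| south | 0.667 | 3.9 | 12.4 | 83.6 |
| south | 1.50 | 7.2 | 20.2 | 71.5 |
| south | 4.00 | 4.5 | 14.3 | 80.5 |

(each reading ± 0.5 percentage points)



- the L in the flask at 3.0 min, as a percentage of the Z charged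
- the E in the flask at 3.0 min, as a percentage of the Z charged
- the Z in the flask at 3.0 min, as a percentage of the Z charged

The flask is read 1.0 min after its last portion of Q, and the south-west run has the same schedule. There the bound part falls from 29.5% at 2.50 min to 15.5% at 4.00 min, a decay of 0.429 min⁻¹, so I read 23.8% at 3.0 min. Scaled in proportion to the Q charged, that gives 31.7% bound in the flask.

That proportion is the weak link: the bound part is taken out of the free Z, and a straight proportion in the charge ignores that. So take bound Z over free Z, divided by the Q charged, which I read for the south-west run at 3.0 min as 0.0347 mM⁻¹; call this the odds per charge. The test is 4.00 min, where each of the earlier runs has a reading: the odds per charge there read 0.0196 mM⁻¹, 0.0204 mM⁻¹ and 0.0202 mM⁻¹, level within the scatter, even with more Z in the south run.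

For the flask I reckon odds of 0.417, and so free Z of 70.6%. To split the bound part, take an even split as the zero. The fullest reading of each run gives L a selectivity of 0.247, a quarter. My numbers are L 7.26% and E 22.1%.

The forecast, a little apart from these, reads L 7%, E 22% and Z 71%, on the step “Scaling by 1.25 gives about 29–30% converted at 3.0 min”.

The flask gives L 6.85%, E 21.9% and Z 71.2%, with Q at 10.4% of its own charge. Its odds per charge come to 0.0337 mM⁻¹, against the 0.0347 mM⁻¹ carried from the south-west run.

    Z + Q ⇌ L (K = 76.0 M⁻¹, k = 49.0 M⁻¹ s⁻¹)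
    Z + Q ⇌ E (K = 220 M⁻¹, k = 16.0 M⁻¹ s⁻¹)
    Q → J (k = 0.0290 s⁻¹)

In the neighbour charged with 4.8 mM of Q, the carried 0.0347 mM⁻¹ gives free Z of 85.7%. The computed neighbour holds 86.0%.

All runs are calculated on assumed constants; scatter was added.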